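**Retrosynthetic overview**
- The route rests on the 4-pyranone ring of the tetrahydrochromone half (O1, C2, C3, C4, C4a, C8a). It is a 3-oxo-5-phenylpentanoyl unit laid across C8a (ketone level) and C4a (α-methylene level) of a cyclohexane that already carries O5, O6, O7 and the C8 aryl ether.
- Key disconnection: C4–C4a and O1–C8a, that is, an enamine (N on C8a, C8a=C4a) plus the acylketene released from the 6-phenethyl dioxinone. The enamine is made by Pd amination of the C8a vinyl bromide inherited from the microbial bromodiene diol, so its regiochemistry is built in.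
- The C8–OAr bond comes from two successive Mitsunobu inversions (net retention) with the 6-hydroxychromone. O5 and O6 come from anti epoxidation and allylic opening. O6/O7 are tied as a butane-2,3-diacetal, which leaves O8 free and holds C5–O pseudoequatorial.
- The aryl chromone comes from paeonol by bromination, Claisen condensation/cyclodehydration and borylation–oxidation.
- Ring order: carbocycle (present in the diol), aryl chromone pyranone ring (step 8), tetrahydrochromone pyranone ring last (step 13), then deprotection.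

Key step: step 13

Remark: diol 1 is taken as the commercial microbial oxidation product of bromobenzene. Its ring carbons keep the target's locants throughout (C8 = carbinol carbon next to C–Br, C8a = C–Br, C7 = the other carbinol carbon), α is the face of its two hydroxyls (target = 5α,6β,7α,8α), and BDA is the (2S,3S)-2,3-dimethoxybutane-2,3-diyl bridge with both methoxy groups axial.

**Route**

Step 1
Reactants: 1 (1S,2S)-3-bromocyclohexa-3,5-diene-1,2-diol
Product: 2 acetonide (3aS,7aS)-4-bromo-2,2-dimethyl-3a,7a-dihydro-1,3-benzodioxole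
Conditions: Me2C(OMe)2, p-TsOH (cat.), acetone, 0 °C → rt; used at once
Reagents that add atoms: 2,2-dimethoxypropane, COC(C)(C)OC
Why: Acid-catalysed acetal exchange closes the cis-fused dioxolane on the 7α,8α-diol (acetonide protection), which blocks both hydroxyls and shields the α face.

Step 2
Reactants: 2 acetonide
Product: 3 anti epoxide of 2 (C5–C6 oxirane on the β face; C8a(Br)=C4a alkene kept)
Conditions: mCPBA, CH2Cl2, 0 °C → rt
Reagents that add atoms: meta-chloroperoxybenzoic acid, OOC(=O)c1cccc(Cl)c1
Why: Prilezhaev epoxidation takes the more electron-rich, bromine-free C5=C6 alkene from the β face, opposite the dioxolane, which sets the C6–O bond β.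

Step 3
Reactants: 3 anti epoxide
Product: 4 bromocyclohexene with 5α-benzyloxy, 6β-hydroxy and the 7α,8α-acetonide
Conditions: BnOH (5 equiv), BF3·OEt2 (cat.), CH2Cl2, −30 → 0 °C
Reagents that add atoms: benzyl alcohol, OCc1ccccc1
Why: Lewis acid-promoted SN2 opening of the vinyl oxirane occurs at the allylic carbon C5 with inversion, so the benzyl ether is set α, trans to the 6β-hydroxyl.

Step 4
Reactants: 4 benzyl ether acetonide
Product: 6 BDA alcohol (8a-bromo-5α-benzyloxy-6β,7α-O-BDA-cyclohexen-8α-ol), via triol 5 (not isolated)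
Conditions: butane-2,3-dione, HC(OMe)3, CSA (cat.), MeOH, reflux
Reagents that add atoms: butane-2,3-dione, CC(=O)C(C)=O; methanol, CO
Why: Acidic methanol removes the isopropylidene group and the butane-2,3-diacetal then forms under thermodynamic control only across the trans-diequatorial O6/O7 pair (trans-fused dioxane, both acetal centres set S by the double anomeric effect), so the cis allylic C8 hydroxyl stays free, as in the same protection of shikimate esters.

Step 5
Reactants: 6 BDA alcohol
Product: 7 8β-(4-nitrobenzoate) of the BDA bromocyclohexene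
Conditions: 4-O2NC6H4CO2H, PPh3, DIAD, THF, 0 °C → rt
Reagents that add atoms: 4-nitrobenzoic acid, OC(=O)c1ccc(cc1)[N+](=O)[O-]
Why: Mitsunobu esterification with an acidic carboxylic acid displaces the activated pseudoaxial C8 oxygen by SN2, inverting C8 from α to β.

Step 6
Reactants: 7 8β-(4-nitrobenzoate)
Product: 8 8β-alcohol (C8 epimer of 6)
Conditions: K2CO3 (cat.), MeOH, 0 °C → rt
Reagents that add atoms: none
Why: Transesterification cleaves the ester at the acyl carbon, so the 8β configuration is kept and the vinyl bromide and diacetal are untouched.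

Step 7
Reactants: 9 paeonol (1-(2-hydroxy-4-methoxyphenyl)ethan-1-one)
Product: 10 1-(5-bromo-2-hydroxy-4-methoxyphenyl)ethan-1-one
Conditions: NBS, MeCN, 0 °C → rt
Reagents that add atoms: N-bromosuccinimide, BrN1C(=O)CCC1=O
Why: Electrophilic aromatic bromination goes para to the phenol and ortho to the methoxy group (C5), the activated position that is not flanked by two substituents.

Step 8
Reactants: 10 bromopaeonol; 11 ethyl 3-phenylpropanoate
Product: 13 6-bromo-7-methoxy-2-(2-phenylethyl)-4H-chromen-4-one, via diketone 12 (not isolated)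
Conditions: NaH (4 equiv), THF, reflux; then conc. HCl, AcOH, 90 °C
Reagents that add atoms: none
Why: Claisen condensation of the acetophenone dianion with the ester gives the 1,3-diketone, which cyclodehydrates under acid to the 2-substituted chromone.

Step 9
Reactants: 13 bromochromone
Product: 15 6-hydroxy-7-methoxy-2-(2-phenylethyl)-4H-chromen-4-one, via pinacol boronate 14 (not isolated)
Conditions: B2pin2, PdCl2(dppf), KOAc, 1,4-dioxane, 90 °C; then NaBO3·4H2O, THF/H2O, rt
Reagents that add atoms: bis(pinacolato)diboron, CC1(C)OB(OC1(C)C)B1OC(C)(C)C(C)(C)O1 (boron of 14); sodium perborate, [Na+].[Na+].O[B-]1(O)OO[B-](O)(O)OO1 (phenol oxygen)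
Why: Miyaura borylation of the aryl bromide followed by perborate oxidation of the C–B bond (1,2-aryl shift to oxygen) gives the phenol under conditions mild enough for the chromone.

Step 10
Reactants: 16 2,2,6-trimethyl-4H-1,3-dioxin-4-one; 17 benzyl bromide
Product: 19 2,2-dimethyl-6-(2-phenylethyl)-4H-1,3-dioxin-4-one, via lithium dienolate 18 (not isolated)
Conditions: LiN(iPr)2 (commercial solution), THF/DMPU, −78 °C; then BnBr, −78 → −30 °C
Reagents that add atoms: none
Why: γ-Deprotonation of the dioxinone gives the extended dienolate, which is benzylated at the exocyclic carbon (vinylogous enolate alkylation).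

Step 11
Reactants: 8 8β-alcohol; 15 hydroxychromone
Product: 20 8α-aryl ether (8a-bromo-5α-benzyloxy-6β,7α-O-BDA-cyclohexene carrying the 7-methoxy-4-oxo-2-(2-phenylethyl)chromen-6-yloxy group at C8α)
Conditions: PPh3, DIAD, THF, 0 °C → rt
Reagents that add atoms: none
Why: Mitsunobu etherification lets the phenol displace the activated pseudoequatorial 8β-oxygen by SN2 from the α face, so the aryl ether ends cis to O7 with net retention over steps 5, 6 and 11.

Step 12
Reactants: 20 8α-aryl ether vinyl bromide
Product: 21 morpholine enamine (N on C8a, C8a=C4a; 8α-aryloxy, 5α-benzyloxy, 6β,7α-O-BDA)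
Conditions: morpholine (1.5 equiv), Pd2(dba)3, rac-BINAP, Cs2CO3, toluene, 90 °C, Ar; filtered through Celite under Ar, concentrated, used crude
Reagents that add atoms: morpholine, C1COCCN1
Why: Buchwald–Hartwig-type amination of the alkenyl bromide with a secondary amine (oxidative addition of zerovalent palladium into C8a–Br, then C–N reductive elimination) puts nitrogen on C8a and leaves the double bond at C8a=C4a, so the enamine regiochemistry is fixed by the bromide and C8 never passes through an enolisable ketone.

Step 13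
Reactants: 21 morpholine enamine; 19 2,2-dimethyl-6-(2-phenylethyl)-4H-1,3-dioxin-4-one
Product: 24 protected target (5-O-benzyl-6,7-O-BDA tetrahydrochromone 8α-aryl ether), via acylketene 22 (not isolated), via aminal 23 (not isolated)
Conditions: 19 (2.5 equiv), toluene, 110 °C, N2 sweep; then SiO2, CH2Cl2, rt
Reagents that add atoms: none
Why: On heating, 19 loses acetone by retro-[4+2] to give acylketene 22, whose ketene carbon is attacked by the enamine β-carbon C4a (C4–C4a bond); the enolate oxygen of the zwitterion then adds to the iminium carbon C8a (O1–C8a bond, 6-exo-trig, overall a stepwise formal hetero-[4+2]) to give aminal 23, and E1cB loss of morpholine across C4a–C8a delivers the 4-pyranone. The closest known reaction is the γ-pyrone annulation of cyclohexanone enamines with diketene or dioxinone-derived acylketenes, the standard entry to 5,6,7,8-tetrahydrochromones. The only ring closed is the pyranone ring (O1, C2, C3, C4, C4a, C8a), and no lasting stereocentre is formed: the two transient centres of 23 (C4a, C8a) become sp2 and C5 to C8 are spectators. Site selectivity (acylation at C4a, none at C8) is secured by the fixed position of the enamine double bond and by the pseudoaxial C8 aryloxy group, which keeps C8–H out of conjugation. Chemoselectivity needs the enamine to be the only nucleophile, hence no free OH or NH in 21, and needs the C5 benzyloxy group to survive 110 °C, which the trans-fused diacetal favours by holding C5–O pseudoequatorial, near the nodal plane of the enamine π system, so that 1,4-elimination is stereoelectronically poor. Excess 19 acylates the morpholine set free and keeps it away from the two chromone-type rings.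

Step 14
Reactants: 24 protected target
Product: 26 target (5S,6R,7S,8S)-5,6,7-trihydroxy-8-{[7-methoxy-4-oxo-2-(2-phenylethyl)-4H-chromen-6-yl]oxy}-2-(2-phenylethyl)-5,6,7,8-tetrahydro-4H-chromen-4-one, via diol 25 (not isolated)
Conditions: TFA/H2O (9:1), 0 °C → rt; evaporation (toluene azeotrope); then BCl3 (6 equiv), C6HMe5 (6 equiv), CH2Cl2, −78 °C; MeOH quench
Reagents that add atoms: none
Why: Aqueous acid hydrolyses the diacetal, and BCl3 with pentamethylbenzene as benzyl cation scavenger then cleaves the C5 benzyl ether at −78 °C (Lewis acid debenzylation) without touching the aryl methyl ether, the C8 aryl ether or the protonation-deactivated pyranones, so no stereocentre is disturbed.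

**Compound list**
1 | (1S,2S)-3-bromocyclohexa-3,5-diene-1,2-diol | O[C@@H]1C(Br)=CC=C[C@@H]1O | starting material
2 | (3aS,7aS)-4-bromo-2,2-dimethyl-3a,7a-dihydro-1,3-benzodioxole | CC1(C)O[C@@H]2C(Br)=CC=C[C@@H]2O1 | intermediate
3 | anti (β) C5–C6 epoxide of 2 | CC1(C)O[C@@H]2C(Br)=C[C@H]3O[C@H]3[C@@H]2O1 | intermediate
4 | 5α-benzyloxy-6β-hydroxy-7α,8α-acetonide of the 8a-bromocyclohexene | CC1(C)O[C@@H]2C(Br)=C[C@H](OCc3ccccc3)[C@@H](O)[C@@H]2O1 | intermediate
5 | 5α-benzyloxy-8a-bromocyclohexene-6β,7α,8α-triol (not isolated) | O[C@@H]1C(Br)=C[C@H](OCc2ccccc2)[C@@H](O)[C@@H]1O | intermediate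
6 | BDA alcohol: 5α-benzyloxy-8a-bromo-6β,7α-O-BDA-cyclohexen-8α-ol | O[C@@H]1C(Br)=C[C@H](OCc2ccccc2)[C@H]2O[C@](C)(OC)[C@@](C)(OC)O[C@H]12 | intermediate
7 | 8β-(4-nitrobenzoate) of the BDA bromocyclohexene | O=C(O[C@H]1C(Br)=C[C@H](OCc2ccccc2)[C@H]2O[C@](C)(OC)[C@@](C)(OC)O[C@H]12)c1ccc(cc1)[N+](=O)[O-] | intermediate
8 | 8β-alcohol (C8 epimer of 6) | O[C@H]1C(Br)=C[C@H](OCc2ccccc2)[C@H]2O[C@](C)(OC)[C@@](C)(OC)O[C@H]12 | intermediate
9 | paeonol, 1-(2-hydroxy-4-methoxyphenyl)ethan-1-one | CC(=O)c1ccc(OC)cc1O | starting material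
10 | 1-(5-bromo-2-hydroxy-4-methoxyphenyl)ethan-1-one | CC(=O)c1cc(Br)c(OC)cc1O | intermediate
11 | ethyl 3-phenylpropanoate | CCOC(=O)CCc1ccccc1 | starting material
12 | 1-(5-bromo-2-hydroxy-4-methoxyphenyl)-5-phenylpentane-1,3-dione (not isolated) | COc1cc(O)c(cc1Br)C(=O)CC(=O)CCc1ccccc1 | intermediate
13 | 6-bromo-7-methoxy-2-(2-phenylethyl)-4H-chromen-4-one | COc1cc2oc(CCc3ccccc3)cc(=O)c2cc1Br | intermediate
14 | 7-methoxy-2-(2-phenylethyl)-6-(pinacolatoboryl)-4H-chromen-4-one (not isolated) | COc1cc2oc(CCc3ccccc3)cc(=O)c2cc1B1OC(C)(C)C(C)(C)O1 | intermediate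
15 | 6-hydroxy-7-methoxy-2-(2-phenylethyl)-4H-chromen-4-one | COc1cc2oc(CCc3ccccc3)cc(=O)c2cc1O | intermediate
16 | 2,2,6-trimethyl-4H-1,3-dioxin-4-one | CC1=CC(=O)OC(C)(C)O1 | starting material
17 | benzyl bromide | BrCc1ccccc1 | starting material
18 | lithium dienolate of 16 (not isolated) | [Li+].[O-]C1=CC(=C)OC(C)(C)O1 | intermediate
19 | 2,2-dimethyl-6-(2-phenylethyl)-4H-1,3-dioxin-4-one | CC1(C)OC(CCc2ccccc2)=CC(=O)O1 | intermediate
20 | 8α-aryl ether of the BDA bromocyclohexene | COc1cc2oc(CCc3ccccc3)cc(=O)c2cc1O[C@@H]1C(Br)=C[C@H](OCc2ccccc2)[C@H]2O[C@](C)(OC)[C@@](C)(OC)O[C@H]12 | intermediate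
21 | morpholine enamine (N on C8a, C8a=C4a) | COc1cc2oc(CCc3ccccc3)cc(=O)c2cc1O[C@@H]1C(N2CCOCC2)=C[C@H](OCc2ccccc2)[C@H]2O[C@](C)(OC)[C@@](C)(OC)O[C@H]12 | intermediate
22 | acylketene 3-oxo-5-phenylpent-1-en-1-one (not isolated) | O=C=CC(=O)CCc1ccccc1 | intermediate
23 | 8a-morpholino-4a,8a-dihydropyranone aminal, C4a and C8a undefined (not isolated) | COc1cc2oc(CCc3ccccc3)cc(=O)c2cc1O[C@@H]1C2(N3CCOCC3)OC(CCc3ccccc3)=CC(=O)C2[C@H](OCc2ccccc2)[C@H]2O[C@](C)(OC)[C@@](C)(OC)O[C@H]12 | intermediate
24 | 5-O-benzyl-6,7-O-BDA ether of the target | COc1cc2oc(CCc3ccccc3)cc(=O)c2cc1O[C@@H]1c2oc(CCc3ccccc3)cc(=O)c2[C@H](OCc2ccccc2)[C@H]2O[C@](C)(OC)[C@@](C)(OC)O[C@H]12 | intermediate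
25 | 5-O-benzyl ether of the target (not isolated) | COc1cc2oc(CCc3ccccc3)cc(=O)c2cc1O[C@@H]1c2oc(CCc3ccccc3)cc(=O)c2[C@H](OCc2ccccc2)[C@@H](O)[C@@H]1O | intermediate
26 | (5S,6R,7S,8S)-5,6,7-trihydroxy-8-{[7-methoxy-4-oxo-2-(2-phenylethyl)-4H-chromen-6-yl]oxy}-2-(2-phenylethyl)-5,6,7,8-tetrahydro-4H-chromen-4-one | COc1cc2oc(CCc3ccccc3)cc(=O)c2cc1O[C@@H]1c2oc(CCc3ccccc3)cc(=O)c2[C@H](O)[C@@H](O)[C@@H]1O | target

**Step count**
Total: 14 steps. Longest linear sequence: 10 steps (1 → 2 → 3 → 4 → 6 → 7 → 8 → 20 → 21 → 24 → 26; steps 1–6 and 11–14).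

**Steps most likely to fail**

Step 13 (key annulation). The enamine may lose benzyl alcohol by thermal 1,4-elimination and then aromatise. C-acylation at the hindered C4a may be slower than self-condensation of the acylketene. Morpholine may be lost incompletely from the aminal. The fallback replaces the thermal acylketene by a low-temperature acylation followed by cycloisomerisation. It sets out from enamine 21 and comes back at 24. 4-Phenylbut-1-yne is lithiated (n-BuLi, THF, −78 °C) and carboxylated with CO2 to 5-phenylpent-2-ynoic acid F1, which oxalyl chloride (cat. DMF, CH2Cl2) turns into 5-phenylpent-2-ynoyl chloride F2. Stork acylation of 21 with F2 (Et3N, CH2Cl2, −20 → 0 °C) and buffered aqueous hydrolysis (AcOH/NaOAc) should give the alkynyl 1,3-diketone F3. Its enol oxygen on C8a then adds 6-endo-dig to the ynone (cat. TfOH, CH2Cl2, rt) to close the same pyranone ring and give 24.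

Step 12 (enamine by Pd amination). Oxidative addition at C8a–Br may compete with ionisation of the allylic C8 aryl ether by zerovalent palladium. The base may damage the chromone at 90 °C. The enamine may hydrolyse on handling. The fallback makes the enamine by condensation. It sets out from 20 and comes back at 21. Miyaura borylation (B2pin2, PdCl2(dppf), KOAc, dioxane, 80 °C) should give the alkenyl pinacol boronate F4. Oxidation (NaBO3·4H2O, THF/H2O, 0 °C) gives the α-aryloxy ketone F5. Condensation with morpholine (TiCl4, excess morpholine, toluene, 0 °C → rt) gives 21, the enamine forming toward the C4a methylene because the C8 side would suffer allylic strain.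

Step 11 (Mitsunobu etherification). The phenol may attack C4a in an SN2′ sense, the activated alcohol may eliminate, or conversion at the hindered secondary carbinol may stall. The fallback forms the ether at the aryl carbon instead, with retention at C8. It sets out from alcohol 6 and bromochromone 13 and comes back at 20, bypassing steps 5 and 6. Halogen exchange on 13 (NaI, CuI, trans-N,N'-dimethylcyclohexane-1,2-diamine, dioxane, 110 °C) gives 6-iodo-7-methoxy-2-(2-phenylethyl)-4H-chromen-4-one F6. Ullmann-type O-arylation of 6 with F6 (CuI, 3,4,7,8-tetramethyl-1,10-phenanthroline, Cs2CO3, toluene, 110 °C) gives 20. It is not the first choice because selectivity for the aryl iodide over the vinyl bromide and efficiency with a hindered secondary alcohol are less predictable.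

**Further compounds**
F1 | step 13 | 5-phenylpent-2-ynoic acid | OC(=O)C#CCCc1ccccc1
F2 | step 13 | 5-phenylpent-2-ynoyl chloride | ClC(=O)C#CCCc1ccccc1
F3 | step 13 | alkynyl 1,3-diketone: 8a-ketone of the 8α-aryloxy-5α-benzyloxy-6β,7α-O-BDA-cyclohexane bearing a 5-phenylpent-2-ynoyl group at C4a (C4a undefined, enolised) | COc1cc2oc(CCc3ccccc3)cc(=O)c2cc1O[C@@H]1C(=O)C(C(=O)C#CCCc2ccccc2)[C@H](OCc2ccccc2)[C@H]2O[C@](C)(OC)[C@@](C)(OC)O[C@H]12
F4 | step 12 | alkenyl pinacol boronate (Bpin on C8a in place of Br in 20) | COc1cc2oc(CCc3ccccc3)cc(=O)c2cc1O[C@@H]1C(B2OC(C)(C)C(C)(C)O2)=C[C@H](OCc2ccccc2)[C@H]2O[C@](C)(OC)[C@@](C)(OC)O[C@H]12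
F5 | step 12 | α-aryloxy ketone (C8a ketone, C4a methylene) | COc1cc2oc(CCc3ccccc3)cc(=O)c2cc1O[C@@H]1C(=O)C[C@H](OCc2ccccc2)[C@H]2O[C@](C)(OC)[C@@](C)(OC)O[C@H]12
F6 | step 11 | 6-iodo-7-methoxy-2-(2-phenylethyl)-4H-chromen-4-one | COc1cc2oc(CCc3ccccc3)cc(=O)c2cc1I
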